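**Retrosynthetic overview**

1. Side chain and stereocentre: L-malic acid 1 is closed to its acetonide (dioxolanone) acid 2. This ring is temporary; it is opened in the last step, where its C=O becomes the C(CH3)2OH carbon.
2. Core: rings A, B and C are bought as genistein 3, so no ring of the target is formed in the route; 3 → 7,4'-bis-MOM ether 4 → 6-iodide 5.
3. Key disconnection C6–CH2: visible-light nickel/iridium decarboxylative coupling of 5 with 2 (as its cesium salt 6) → 7.
4. Last disconnection: two C–CH3 bonds (MeMgBr on the dioxolanone of 7 → diol 8), then MOM removal → erycibenin A 9.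

Assumption: only substrates, intermediates and the target are numbered; reagents that add atoms (2,2-dimethoxypropane, MOMCl, the iodinating salt, MeMgBr) are given with SMILES in their step.

**Route**

Step 1
Reactants: 1 L-malic acid [(S)-2-hydroxybutanedioic acid]
Product: 2 (S)-2-(2,2-dimethyl-5-oxo-1,3-dioxolan-4-yl)acetic acid
Conditions: Me2C(OMe)2 (4 equiv), p-TsOH·H2O (2 mol%), rt, 16 h; crystallise from Et2O/hexane
Reagents that add atoms: 2,2-dimethoxypropane, COC(C)(C)OC
Why: Acid-catalysed transketalisation closes the five-membered dioxolanone on the α-hydroxy acid unit in preference to the six-membered alternative and leaves the CH2CO2H arm free; no bond to the stereocentre is broken, so the (S) configuration of 1 is carried over unchanged.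

Step 2
Reactants: 3 genistein [5,7-dihydroxy-3-(4-hydroxyphenyl)-4H-chromen-4-one]
Product: 4 5-hydroxy-7-(methoxymethoxy)-3-[4-(methoxymethoxy)phenyl]-4H-chromen-4-one
Conditions: MOMCl (2.3 equiv), K2CO3 (4 equiv), acetone, 0 °C → rt, 3 h
Reagents that add atoms: chloromethyl methyl ether, COCCl
Why: Williamson-type O-alkylation of the two acidic phenols (7-OH and 4'-OH), while the 5-OH is held in a hydrogen-bonded chelate with the C4 carbonyl and stays free under carbonate conditions.

Step 3
Reactants: 4 5-hydroxy-7-(methoxymethoxy)-3-[4-(methoxymethoxy)phenyl]-4H-chromen-4-one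
Product: 5 5-hydroxy-6-iodo-7-(methoxymethoxy)-3-[4-(methoxymethoxy)phenyl]-4H-chromen-4-one
Conditions: BnMe3N·ICl2 (1.05 equiv), CaCO3 (1.5 equiv), CH2Cl2/MeOH 5:2, rt, dark, 3 h
Reagents that add atoms: benzyltrimethylammonium dichloroiodate, C[N+](C)(C)Cc1ccccc1.Cl[I-]Cl
Why: Electrophilic aromatic iodination, which in 5-hydroxy-7-alkoxy flavonoids goes ortho to the free 5-OH (C6) and not to C8, the anisole-type ring B being much less reactive; CaCO3 takes up the HCl so the MOM acetals survive.

Step 4
Reactants: 5 5-hydroxy-6-iodo-7-(methoxymethoxy)-3-[4-(methoxymethoxy)phenyl]-4H-chromen-4-one; 2 (S)-2-(2,2-dimethyl-5-oxo-1,3-dioxolan-4-yl)acetic acid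
Product: 7 (5S)-5-{[5-hydroxy-7-(methoxymethoxy)-3-[4-(methoxymethoxy)phenyl]-4-oxo-4H-chromen-6-yl]methyl}-2,2-dimethyl-1,3-dioxolan-4-one, via cesium carboxylate 6 (not isolated)
Conditions: 2 (2.0 equiv), Cs2CO3 (1.0 equiv), Ir[dF(CF3)ppy]2(dtbbpy)PF6 (2 mol%), NiCl2·dme (10 mol%), 4,4'-di-tert-butyl-2,2'-bipyridine (15 mol%), degassed DMF, 450 nm LEDs, 25–30 °C, 24 h
Reagents that add atoms: none
Why: Proposed new method: metallaphotoredox decarboxylative C(sp3)–C(sp2) coupling, used here for the first time with the L-malic acid acetonide acid as a chiral-pool radical synthon for the 2,3-dihydroxy-3-methylbutyl side chain and with a di-ortho-oxygenated 6-iodo-5-hydroxychromen-4-one as the aryl partner; the excited trivalent iridium complex oxidises carboxylate 6, loss of CO2 gives a primary β-oxygenated alkyl radical (which, unlike an alkylzinc or alkylmagnesium species, does not expel its β-oxygen, and whose radical carbon is not the stereocentre, so the (S) centre bought in 1 cannot scramble), zerovalent nickel inserts into the C6–I bond, the arylnickel species captures the radical, and reductive elimination from trivalent nickel forms the C6–CH2 bond while the reduced iridium complex returns nickel to the zerovalent state; using no base beyond what forms 6 keeps the chelated 5-OH protonated, and 450 nm light is not absorbed by the isoflavone; the closest known reaction type is the nickel/iridium photoredox decarboxylative arylation of aliphatic carboxylic acids with aryl halides, for example at the side-chain carboxyl of protected aspartic acid.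

Step 5
Reactants: 7 (5S)-5-{[5-hydroxy-7-(methoxymethoxy)-3-[4-(methoxymethoxy)phenyl]-4-oxo-4H-chromen-6-yl]methyl}-2,2-dimethyl-1,3-dioxolan-4-one
Product: 9 erycibenin A [5,7-dihydroxy-6-[(2S)-2,3-dihydroxy-3-methylbutyl]-3-(4-hydroxyphenyl)-4H-chromen-4-one], via bis-MOM diol 8 (not isolated)
Conditions: MeMgBr (6 equiv), THF, −40 → 0 °C, 2 h; then MeOH, conc. HCl (to ca. 2 M), 40 °C, 3 h
Reagents that add atoms: methylmagnesium bromide, C[Mg]Br
Why: Double Grignard addition to the activated lactone-type carbonyl of the dioxolanone opens the ring and gives the tertiary carbinol faster than α-enolisation at low temperature, so the adjacent stereocentre is kept, while the chromone, a vinylogous ester further deactivated as its magnesium 5-phenoxide, does not compete; the acidic methanol then removes both MOM groups by acetal methanolysis. Four equivalents of MeMgBr are consumed: one by the 5-OH, two by the carbonyl and one by the acetone released.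

**Compound list**

1 | L-malic acid, (S)-2-hydroxybutanedioic acid | OC(=O)C[C@H](O)C(=O)O | starting material
2 | (S)-2-(2,2-dimethyl-5-oxo-1,3-dioxolan-4-yl)acetic acid | CC1(C)O[C@@H](CC(=O)O)C(=O)O1 | intermediate
3 | genistein, 5,7-dihydroxy-3-(4-hydroxyphenyl)-4H-chromen-4-one | O=c1c(-c2ccc(O)cc2)coc2cc(O)cc(O)c12 | starting material
4 | 5-hydroxy-7-(methoxymethoxy)-3-[4-(methoxymethoxy)phenyl]-4H-chromen-4-one | O=c1c(-c2ccc(OCOC)cc2)coc2cc(OCOC)cc(O)c12 | intermediate
5 | 5-hydroxy-6-iodo-7-(methoxymethoxy)-3-[4-(methoxymethoxy)phenyl]-4H-chromen-4-one | O=c1c(-c2ccc(OCOC)cc2)coc2cc(OCOC)c(I)c(O)c12 | intermediate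
6 | cesium (S)-2-(2,2-dimethyl-5-oxo-1,3-dioxolan-4-yl)acetate (not isolated) | CC1(C)O[C@@H](CC(=O)[O-])C(=O)O1.[Cs+] | intermediate
7 | (5S)-5-{[5-hydroxy-7-(methoxymethoxy)-3-[4-(methoxymethoxy)phenyl]-4-oxo-4H-chromen-6-yl]methyl}-2,2-dimethyl-1,3-dioxolan-4-one | CC1(C)O[C@@H](Cc2c(OCOC)cc3occ(-c4ccc(OCOC)cc4)c(=O)c3c2O)C(=O)O1 | intermediate
8 | 5-hydroxy-6-[(2S)-2,3-dihydroxy-3-methylbutyl]-7-(methoxymethoxy)-3-[4-(methoxymethoxy)phenyl]-4H-chromen-4-one (not isolated) | CC(C)(O)[C@@H](O)Cc1c(OCOC)cc2occ(-c3ccc(OCOC)cc3)c(=O)c2c1O | intermediate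
9 | erycibenin A, 5,7-dihydroxy-6-[(2S)-2,3-dihydroxy-3-methylbutyl]-3-(4-hydroxyphenyl)-4H-chromen-4-one | CC(C)(O)[C@@H](O)Cc1c(O)cc2occ(-c3ccc(O)cc3)c(=O)c2c1O | target

**Step count and risks**

Total steps: 5. Longest linear sequence: 4 steps (3 → 4 → 5 → 7 → 9).

Most likely to fail, first: step 4 (the proposed new coupling). The iodide is electron-rich and flanked by two oxygen substituents, so radical capture at nickel may be slow. Likely side products are the proto-deiodinated compound 4 (recyclable) and the aryl ester from O-arylation of the carboxylate; partial deprotonation of the 5-OH could also quench the photocatalyst. The fallback uses known chemistry, sets out from 2 and 5 and comes back at 7. Acid 2 is condensed with N-hydroxyphthalimide (N,N'-diisopropylcarbodiimide, cat. DMAP, CH2Cl2) to the redox-active ester (S)-1,3-dioxoisoindolin-2-yl 2-(2,2-dimethyl-5-oxo-1,3-dioxolan-4-yl)acetate F2. F2 is coupled with 5 by the established nickel-catalysed electroreductive decarboxylative arylation of such esters (NiCl2·6H2O, 2,2'-bipyridine, AgNO3, Mg anode, carbon cathode, DMF, constant current, rt). The radical is then released by cathodic reduction of the ester and not by photo-oxidation of a carboxylate, which removes both the O-arylation channel and the phenol-quenching problem.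

Second: step 5. Excess MeMgBr may attack the isoflavone (C2 or C4) before the dioxolanone is consumed. The fallback places the methyl groups before the isoflavone is present; it sets out from 2 and comes back at 8. Acid 2 is treated with MeMgBr (5 equiv, THF, −20 °C → rt; the carboxylate is inert) and worked up with HCl to give the hydroxy lactone (4S)-4-hydroxy-5,5-dimethyloxolan-2-one F3. CsOH·H2O (1.0 equiv, MeOH/H2O, rt, then evaporation) opens it to cesium (3S)-3,4-dihydroxy-4-methylpentanoate F4, which is used without acidification so it cannot relactonise. F4 is coupled with 5 under the step 4 conditions (which must already have been validated) to give 8, now isolated. The acid stage of step 5 then gives 9.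

Third: step 3. Some C8 iodination or over-iodination may occur. The fallback replaces reagent-controlled electrophilic substitution by delivery through a metal phenoxide; it sets out from 4 and comes back at 5. TlOAc (1.1 equiv, CH2Cl2, rt) converts 4 into the monovalent thallium 5-phenoxide of 4 F1, and I2 (1.05 equiv) then iodinates only ortho to the metal-bound oxygen. C6 is the only free ortho position. This is the established ortho-iodination of thallium phenoxides, applied before to 5-hydroxy-7-alkoxyflavones; thallium salts are highly toxic and need the corresponding handling.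

**Further compounds**

F1 | step 3 | monovalent thallium 5-phenoxide of 4, thallium 7-(methoxymethoxy)-3-[4-(methoxymethoxy)phenyl]-4-oxo-4H-chromen-5-olate | O=c1c(-c2ccc(OCOC)cc2)coc2cc(OCOC)cc([O-])c12.[Tl+]
F2 | step 4 | (S)-1,3-dioxoisoindolin-2-yl 2-(2,2-dimethyl-5-oxo-1,3-dioxolan-4-yl)acetate | CC1(C)O[C@@H](CC(=O)ON2C(=O)c3ccccc3C2=O)C(=O)O1
F3 | step 5 | (4S)-4-hydroxy-5,5-dimethyloxolan-2-one | O=C1C[C@H](O)C(C)(C)O1
F4 | step 5 | cesium (3S)-3,4-dihydroxy-4-methylpentanoate | CC(C)(O)[C@@H](O)CC(=O)[O-].[Cs+]
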